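Retrosynthesis: the two catechol MOM ethers come off last. Before that, ring A is cut at C1'–C6' and C2'–C3', leaving a terminal ynone and a 1-methoxy-3-silyloxybutadiene.
Enabling feature: ring A is a benzene bearing only the acyl carbon at C1' and the hydroxyl at C4', para to each other, with C2', C3', C5' and C6' all CH. A [4+2] addition of a 1,3-dioxygenated diene to HC≡C–C(=O)R, followed by loss of methanol, gives exactly this pattern.
The ynone is cut at C(=O)–C≡ (ethynyl Grignard reagent on an N-methoxy-N-methylamide) and at Cα=Cβ (Horner–Wadsworth–Emmons reaction on the ring B aldehyde).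
Ring B is bought as 2,3,4-trihydroxybenzaldehyde. Its C5–C(CH3)2 bond comes from an aromatic Claisen rearrangement of the O4 prenyl ether, with C3 (oxygen) and C1 (CHO) blocking every other terminus.
Forward order: O4, O3 and O2 are alkylated in turn, then Claisen rearrangement, O4 protection, chain extension to the dienynone, closure of ring A and deprotection.
The target has no stereocentre. Its only stereo-element, the E enone, is set by the olefination and is not touched afterwards.

Key step: step 8

Remark on the chemistry: unprimed locants refer to ring B (C1 enone, C2 OMe, C3 and C4 OH, C5 1,1-dimethylallyl, C6 H). Primed locants refer to ring A (C1' acyl, C4' OH).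

Step 1
Reactants: 1 2,3,4-trihydroxybenzaldehyde; 2 1-bromo-3-methylbut-2-ene (prenyl bromide)
Product: 3 2,3-dihydroxy-4-[(3-methylbut-2-en-1-yl)oxy]benzaldehyde
Conditions: 2 (1.0 equiv), NaHCO3, DMF, 40 °C
Reagents that add atoms: none
Why: Williamson etherification under weak-base control, in which only the 4-OH (phenoxide conjugated with the para formyl group) is appreciably ionised, the 2-OH is held in a hydrogen bond to the aldehyde and the 3-OH is the least acidic, so one equivalent of 2 should alkylate O4 by SN2 without allylic transposition.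

Step 2
Reactants: 3 2,3-dihydroxy-4-[(3-methylbut-2-en-1-yl)oxy]benzaldehyde
Product: 4 2-hydroxy-3-(methoxymethoxy)-4-[(3-methylbut-2-en-1-yl)oxy]benzaldehyde
Conditions: MOMCl (1.1 equiv), K2CO3, acetone, 0 °C to rt
Reagents that add atoms: chloromethyl methyl ether (MOMCl), COCCl
Why: O-alkylation to the MOM acetal follows the classical 4 > 3 > 2 reactivity order of 2,3,4-trihydroxyaryl carbonyl compounds, so the chelated 2-OH should stay free while O3 is capped.

Step 3
Reactants: 4 2-hydroxy-3-(methoxymethoxy)-4-[(3-methylbut-2-en-1-yl)oxy]benzaldehyde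
Product: 5 2-methoxy-3-(methoxymethoxy)-4-[(3-methylbut-2-en-1-yl)oxy]benzaldehyde
Conditions: MeI (excess), K2CO3, DMF, rt to 40 °C
Reagents that add atoms: iodomethane (MeI), CI
Why: Williamson methylation of the last, chelated phenol needs only a polar aprotic solvent and excess MeI, and no other acidic or nucleophilic site is left in 4.

Step 4
Reactants: 5 2-methoxy-3-(methoxymethoxy)-4-[(3-methylbut-2-en-1-yl)oxy]benzaldehyde
Product: 7 4-hydroxy-2-methoxy-3-(methoxymethoxy)-5-(2-methylbut-3-en-2-yl)benzaldehyde, via ortho-dienone 6 (not isolated)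
Conditions: PhNEt2, 190 °C, sealed tube, Ar
Reagents that add atoms: none
Why: In this aromatic Claisen rearrangement the [3,3] shift delivers the allyl unit with inversion to C5, the only ortho carbon that bears hydrogen, because C3 carries OMOM and the para carbon C1 carries CHO so that no onward Cope migration can end in an arene; dienone 6 then tautomerises to phenol 7, and the basic solvent holds back acid-induced ring closure.

Step 5
Reactants: 7 4-hydroxy-2-methoxy-3-(methoxymethoxy)-5-(2-methylbut-3-en-2-yl)benzaldehyde
Product: 8 2-methoxy-3,4-bis(methoxymethoxy)-5-(2-methylbut-3-en-2-yl)benzaldehyde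
Conditions: NaH, MOMCl, DMF, 0 °C to rt
Reagents that add atoms: chloromethyl methyl ether (MOMCl), COCCl
Why: Full deprotonation gives a phenoxide that, although flanked on both sides, should be alkylated by the small and very reactive MOMCl (Williamson-type acetal protection), and the aldehyde cannot enolise.

Step 6
Reactants: 8 2-methoxy-3,4-bis(methoxymethoxy)-5-(2-methylbut-3-en-2-yl)benzaldehyde; 9 diethyl [2-(methoxy(methyl)amino)-2-oxoethyl]phosphonate
Product: 10 (E)-N-methoxy-N-methyl-3-[2-methoxy-3,4-bis(methoxymethoxy)-5-(2-methylbut-3-en-2-yl)phenyl]prop-2-enamide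
Conditions: 9, NaH, THF, 0 °C to rt
Reagents that add atoms: none
Why: Horner–Wadsworth–Emmons olefination with an amide-stabilised phosphonate anion adds reversibly to aromatic aldehydes and should give the E alkene, which is the only stereo-element of the target.

Step 7
Reactants: 10 (E)-N-methoxy-N-methyl-3-[2-methoxy-3,4-bis(methoxymethoxy)-5-(2-methylbut-3-en-2-yl)phenyl]prop-2-enamide; 11 ethynylmagnesium bromide
Product: 13 (E)-1-[2-methoxy-3,4-bis(methoxymethoxy)-5-(2-methylbut-3-en-2-yl)phenyl]pent-1-en-4-yn-3-one, via magnesium hemiaminal chelate 12 (not isolated)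
Conditions: 11 (0.5 M in THF, 2.5 equiv), THF, 0 °C; inverse quench into 0.5 M HCl (aq), 0 °C
Reagents that add atoms: none
Why: In this Weinreb ketone synthesis, 1,2-addition gives chelate 12, which persists until the quench and so prevents over-addition, and pouring into cold acid protonates the released N,O-dimethylhydroxylamine before it can add to the new terminal ynone, while the brief cold contact spares the MOM ethers.

Step 8
Reactants: 13 (E)-1-[2-methoxy-3,4-bis(methoxymethoxy)-5-(2-methylbut-3-en-2-yl)phenyl]pent-1-en-4-yn-3-one; 14 trans-1-methoxy-3-(trimethylsilyloxy)buta-1,3-diene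
Product: 16 (E)-1-(4-hydroxyphenyl)-3-[2-methoxy-3,4-bis(methoxymethoxy)-5-(2-methylbut-3-en-2-yl)phenyl]prop-2-en-1-one, via cyclohexa-1,4-diene cycloadduct 15 (not isolated)
Conditions: 14 (1.5 equiv), BHT (trace), PhMe, 70 °C; then 0.1 M HCl (aq), THF, 0 °C
Reagents that add atoms: none
Why: The donor-substituted diene 14 and the acceptor-substituted triple bond of 13 should join in a thermal normal-electron-demand Diels–Alder reaction, one kinetic step with uneven bond advancement, in which the free CH2 end of 14 (largest HOMO coefficient) leads by bonding to the terminal alkyne carbon (C2'–C3') and the OMe-bearing end follows at the alkyne carbon attached to C=O (C1'–C6'). Ring A is thus closed as a six-membered carbocycle by intermolecular [4+2] cycloaddition and appears first as cyclohexa-1,4-diene 15. Cold dilute acid hydrolyses the silyl enol ether, the resulting β-methoxy ketone expels methanol and the dienone tautomerises, which places the oxygen at C4', opposite the acyl carbon. The closest known reaction type is the benzannulation of 1-alkoxy-3-silyloxybutadienes with acetylenic ketones and esters to give para-hydroxyaryl carbonyl compounds. The single stereocentre of 15 (C6') forms as a racemate under no control and vanishes on aromatisation, so 16 carries no new stereocentre and keeps the E enone. Regioselectivity rests on the matched push–pull polarisation of the two partners, chemoselectivity on the monosubstituted carbonyl-activated alkyne outrunning both the 1,2-disubstituted enone C=C (deactivated by its trialkoxyaryl donor) and the unactivated vinyl group, and acid of this strength and temperature should leave the aryl MOM ethers in place.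

Step 9
Reactants: 16 (E)-1-(4-hydroxyphenyl)-3-[2-methoxy-3,4-bis(methoxymethoxy)-5-(2-methylbut-3-en-2-yl)phenyl]prop-2-en-1-one
Product: 17 (E)-3-[3,4-dihydroxy-2-methoxy-5-(2-methylbut-3-en-2-yl)phenyl]-1-(4-hydroxyphenyl)prop-2-en-1-one (InflamNat:IN0234)
Conditions: 3 M HCl (aq), MeOH, 50 °C
Reagents that add atoms: none
Why: Acid-catalysed acetal exchange with methanol removes both MOM groups, the monosubstituted vinyl group on a quaternary carbon is not protonated by acid of this strength, and the 2-OMe group rules out cyclisation onto the enone.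

Compound list
1 | 2,3,4-trihydroxybenzaldehyde | O=Cc1ccc(O)c(O)c1O | starting material
2 | 1-bromo-3-methylbut-2-ene | CC(C)=CCBr | starting material
3 | 2,3-dihydroxy-4-[(3-methylbut-2-en-1-yl)oxy]benzaldehyde | O=Cc1ccc(OCC=C(C)C)c(O)c1O | intermediate
4 | 2-hydroxy-3-(methoxymethoxy)-4-[(3-methylbut-2-en-1-yl)oxy]benzaldehyde | O=Cc1ccc(OCC=C(C)C)c(OCOC)c1O | intermediate
5 | 2-methoxy-3-(methoxymethoxy)-4-[(3-methylbut-2-en-1-yl)oxy]benzaldehyde | O=Cc1ccc(OCC=C(C)C)c(OCOC)c1OC | intermediate
6 | 6-methoxy-5-(methoxymethoxy)-3-(2-methylbut-3-en-2-yl)-4-oxocyclohexa-1,5-diene-1-carbaldehyde (racemic, not isolated) | C=CC(C)(C)C1C=C(C=O)C(OC)=C(OCOC)C1=O | intermediate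
7 | 4-hydroxy-2-methoxy-3-(methoxymethoxy)-5-(2-methylbut-3-en-2-yl)benzaldehyde | C=CC(C)(C)c1cc(C=O)c(OC)c(OCOC)c1O | intermediate
8 | 2-methoxy-3,4-bis(methoxymethoxy)-5-(2-methylbut-3-en-2-yl)benzaldehyde | C=CC(C)(C)c1cc(C=O)c(OC)c(OCOC)c1OCOC | intermediate
9 | diethyl [2-(methoxy(methyl)amino)-2-oxoethyl]phosphonate | CCOP(=O)(CC(=O)N(C)OC)OCC | starting material
10 | (E)-N-methoxy-N-methyl-3-[2-methoxy-3,4-bis(methoxymethoxy)-5-(2-methylbut-3-en-2-yl)phenyl]prop-2-enamide | C=CC(C)(C)c1cc(/C=C/C(=O)N(C)OC)c(OC)c(OCOC)c1OCOC | intermediate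
11 | ethynylmagnesium bromide | C#C[Mg]Br | starting material
12 | bromomagnesium alkoxide of (E)-3-[methoxy(methyl)amino]-1-[2-methoxy-3,4-bis(methoxymethoxy)-5-(2-methylbut-3-en-2-yl)phenyl]pent-1-en-4-yn-3-ol (racemic, not isolated) | C=CC(C)(C)c1cc(/C=C/C(O[Mg]Br)(C#C)N(C)OC)c(OC)c(OCOC)c1OCOC | intermediate
13 | (E)-1-[2-methoxy-3,4-bis(methoxymethoxy)-5-(2-methylbut-3-en-2-yl)phenyl]pent-1-en-4-yn-3-one | C=CC(C)(C)c1cc(/C=C/C(=O)C#C)c(OC)c(OCOC)c1OCOC | intermediate
14 | trans-1-methoxy-3-(trimethylsilyloxy)buta-1,3-diene | CO/C=C/C(=C)O[Si](C)(C)C | starting material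
15 | (E)-1-[6-methoxy-4-(trimethylsilyloxy)cyclohexa-1,4-dien-1-yl]-3-[2-methoxy-3,4-bis(methoxymethoxy)-5-(2-methylbut-3-en-2-yl)phenyl]prop-2-en-1-one (racemic, not isolated) | C=CC(C)(C)c1cc(/C=C/C(=O)C2=CCC(O[Si](C)(C)C)=CC2OC)c(OC)c(OCOC)c1OCOC | intermediate
16 | (E)-1-(4-hydroxyphenyl)-3-[2-methoxy-3,4-bis(methoxymethoxy)-5-(2-methylbut-3-en-2-yl)phenyl]prop-2-en-1-one | C=CC(C)(C)c1cc(/C=C/C(=O)c2ccc(O)cc2)c(OC)c(OCOC)c1OCOC | intermediate
17 | (E)-3-[3,4-dihydroxy-2-methoxy-5-(2-methylbut-3-en-2-yl)phenyl]-1-(4-hydroxyphenyl)prop-2-en-1-one | C=CC(C)(C)c1cc(/C=C/C(=O)c2ccc(O)cc2)c(OC)c(O)c1O | target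

Total step count: 9. Longest linear sequence: 9 steps (1 to 17).

Steps most likely to fail

Step 8. The cross-conjugated dienynone may oligomerise or pick up adventitious nucleophiles faster than it cycloadds. The diene may lose its silyl group on prolonged heating, or the aromatisation acid may begin to strip the MOM ethers. The fallback sets out from diene 14 and aldehyde 8 and comes back at 16. It moves the arene construction to the simplest terminal ynone and joins the two halves afterwards. Diene 14 and but-3-yn-2-one (PhMe, 80 °C) should give 1-[6-methoxy-4-(trimethylsilyloxy)cyclohexa-1,4-dien-1-yl]ethan-1-one F1, which dilute HCl in THF converts to 4-hydroxyacetophenone F2. A Claisen–Schmidt condensation of F2 with 8 (excess KOH, EtOH, rt) then forms the Cα=Cβ bond and should deliver 16 directly. Steps 6 and 7 and the fragile dienynone are bypassed.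

Step 4. At the temperature required, three side processes may compete with the [3,3] shift. These are thermal loss of the prenyl group, isomerisation of the new side chain along the abnormal Claisen pathway, and ring closure of the liberated phenol onto the vinyl group. The fallback sets out from 1 and comes back at 8, and it makes the C5–C(CH3)2 bond by cross-coupling instead of by a sigmatropic shift.
- Compound 1 is protected at O3 and O4 (MOMCl, 2.2 equiv, K2CO3, acetone) to give 2-hydroxy-3,4-bis(methoxymethoxy)benzaldehyde F3.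
- F3 is methylated (MeI, K2CO3, DMF) to give 2-methoxy-3,4-bis(methoxymethoxy)benzaldehyde F4.
- F4 is brominated with NBS in MeCN at C5, the position para to OMe, ortho to OMOM and meta to CHO, to give 5-bromo-2-methoxy-3,4-bis(methoxymethoxy)benzaldehyde F5.
- A branched-selective allyl–aryl Suzuki–Miyaura coupling of F5 with 3-methylbut-2-enylboronic acid pinacol ester should attach the quaternary carbon and give 8. The conditions are Pd(OAc)2, a bulky biaryl dialkylphosphine chosen for attack through the γ-carbon, K3PO4 and aqueous THF.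

Step 1. Over-alkylation, alkylation at O3 or O2, or C-prenylation of the electron-rich ring may erode the selectivity for O4. The fallback sets out from 1 and comes back at 5. It ties O3 and O4 together temporarily so that the methyl ether is placed first.
- Heating 1 with dichlorodiphenylmethane should give 4-hydroxy-2,2-diphenyl-1,3-benzodioxole-5-carbaldehyde F6, the chelated 2-OH staying outside the ketal.
- Methylation (MeI, K2CO3, DMF) gives 4-methoxy-2,2-diphenyl-1,3-benzodioxole-5-carbaldehyde F7.
- Aqueous acetic acid at reflux releases 3,4-dihydroxy-2-methoxybenzaldehyde F8.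
- The well-established 4-selective alkylation of 3,4-dihydroxybenzaldehydes (2, NaHCO3, DMF) gives 3-hydroxy-2-methoxy-4-[(3-methylbut-2-en-1-yl)oxy]benzaldehyde F9.
- MOMCl with K2CO3 converts F9 into 5. This detour also removes the selectivity demand of step 2.

Further compounds
F1 | step 8 | 1-[6-methoxy-4-(trimethylsilyloxy)cyclohexa-1,4-dien-1-yl]ethan-1-one (racemic) | CC(=O)C1=CCC(O[Si](C)(C)C)=CC1OC
F2 | step 8 | 4-hydroxyacetophenone | CC(=O)c1ccc(O)cc1
F3 | step 4 | 2-hydroxy-3,4-bis(methoxymethoxy)benzaldehyde | O=Cc1ccc(OCOC)c(OCOC)c1O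
F4 | step 4 | 2-methoxy-3,4-bis(methoxymethoxy)benzaldehyde | O=Cc1ccc(OCOC)c(OCOC)c1OC
F5 | step 4 | 5-bromo-2-methoxy-3,4-bis(methoxymethoxy)benzaldehyde | O=Cc1cc(Br)c(OCOC)c(OCOC)c1OC
F6 | step 1 | 4-hydroxy-2,2-diphenyl-1,3-benzodioxole-5-carbaldehyde | O=Cc1ccc2OC(c3ccccc3)(c3ccccc3)Oc2c1O
F7 | step 1 | 4-methoxy-2,2-diphenyl-1,3-benzodioxole-5-carbaldehyde | O=Cc1ccc2OC(c3ccccc3)(c3ccccc3)Oc2c1OC
F8 | step 1 | 3,4-dihydroxy-2-methoxybenzaldehyde | O=Cc1ccc(O)c(O)c1OC
F9 | step 1 | 3-hydroxy-2-methoxy-4-[(3-methylbut-2-en-1-yl)oxy]benzaldehyde | O=Cc1ccc(OCC=C(C)C)c(O)c1OC
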